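**Retrosynthetic overview**

1. Names used: ring A = the 2,2-dimethyl-dihydropyran ring (its O–CMe2 carbon = C-q); ring B = the second pyran ring; C-a = ring-fusion CH bonded to C-q; C-b = ring-fusion O–CH; C-c = the ring-B CH that carries the side chain. Descriptors are given in the order (a,b,c); the target is (aR,bS,cR).
2. Endgame: the tertiary alcohol comes from Markovnikov hydration of a methallyl group. The methallyl group is put on C-c by SN1 allylation of a C-c carbinol from the convex face. The carbinol comes from a C-c ketone by asymmetric transfer hydrogenation run as a kinetic resolution, which is the source of absolute configuration.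
3. Key disconnection: the C-a–C-q bond of ring A, formed last in the ring system by a redox-neutral 1,5-hydride shift/cyclization of an isopropyl ether onto the ring-B γ-pyranone of a flat, achiral precursor. One operation makes C-b–H, the C-a–C-q bond, ring A and the cis ring fusion.
4. Enabling feature: C-q sits on the oxygen at C4 of quinolone A, whose C3 is bonded to C-b, so the CMe2–H is 1,5 to C-b. C-b is both the O-bearing carbon and the β-carbon of the ring-B enone (C-a = α-carbon, C-c = carbonyl). Hydride transfer to C-b therefore creates an oxocarbenium at C-q and an enolate at C-a, 1,6 to each other.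
5. Precursor: ring B (pyranone) is built first by Claisen–Schmidt condensation of a 3-formyl- and a 3-acetyl-4-hydroxyquinolone and iodine/DMSO oxidative cyclization, then O-isopropylation. Ring order: B, then A.

Key step: step 5

Assumption: 3-acetyl-4-hydroxy-1-methylquinolin-2(1H)-one is taken as a catalogue compound; racemic compounds are drawn as the enantiomer that is carried on.

**Step 1**
Reactants: 1 4-hydroxy-1-methylquinolin-2(1H)-one
Product: 2 4-hydroxy-1-methyl-2-oxo-1,2-dihydroquinoline-3-carbaldehyde
Conditions: CHCl3, aq NaOH, 60 °C; then aq HCl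
Reagents that add atoms: chloroform (ClC(Cl)Cl); sodium hydroxide ([Na+].[OH-])
Why: Reimer–Tiemann formylation at the nucleophilic C3 of the quinolonolate, the only free enol carbon, should give the aldehyde, which is stabilized as the chelated enol.

**Step 2**
Reactants: 2 4-hydroxy-1-methyl-2-oxo-1,2-dihydroquinoline-3-carbaldehyde; 3 3-acetyl-4-hydroxy-1-methylquinolin-2(1H)-one
Product: 4 (E)-4-hydroxy-3-[3-(4-hydroxy-1-methyl-2-oxo-1,2-dihydroquinolin-3-yl)prop-2-enoyl]-1-methylquinolin-2(1H)-one
Conditions: piperidine (cat.), n-BuOH, reflux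
Reagents that add atoms: none
Why: Claisen–Schmidt (aldol) condensation in which piperidine activates the chelated formyl group of 2 as an iminium/enaminone and the acidic acetyl CH3 of 3 condenses with it, loss of water giving the conjugated E-enone.

**Step 3**
Reactants: 4 (E)-enone from step 2
Product: 6 2-(4-hydroxy-1-methyl-2-oxo-1,2-dihydroquinolin-3-yl)-6-methyl-4H-pyrano[3,2-c]quinoline-4,5(6H)-dione, via dihydropyranone 5 (not isolated)
Conditions: I2 (10 mol %), DMSO, 120 °C
Reagents that add atoms: none
Why: Iodine/DMSO oxidative cyclization of a 2'-hydroxychalcone-type enone: the 4-OH beside the ketone adds 6-endo to the enone β-carbon to give 5, which is dehydrogenated by iodination/HI loss while DMSO re-oxidizes HI, so ring B arrives as a γ-pyranone.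

**Step 4**
Reactants: 6 free-hydroxy pyranone from step 3
Product: 7 6-methyl-2-[1-methyl-2-oxo-4-(propan-2-yloxy)-1,2-dihydroquinolin-3-yl]-4H-pyrano[3,2-c]quinoline-4,5(6H)-dione
Conditions: 2-iodopropane, K2CO3, DMF, 60 °C
Reagents that add atoms: 2-iodopropane (CC(C)I)
Why: Williamson O-alkylation of the only acidic hydroxyl; C3 of that quinolone is already substituted, so the ambident anion should be alkylated on the 4-oxygen, which installs the future C-q with its hydrogen.

**Step 5**
Reactants: 7 isopropyl ether from step 4
Product: 10 rac-(aR,bS)-configured cis-fused pentacyclic ketone (ring A closed; C-c = C=O), via silyloxypyrylium triflate 8 (not isolated), via oxocarbenium silyl dienol ether 9 (not isolated)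
Conditions: TMSOTf (20 mol %), ClCH2CH2Cl, 60 °C; aq NaHCO3
Reagents that add atoms: none
Why: Proposed new method: O-silylation of the C-c carbonyl turns the γ-pyranone of 7 into 4-silyloxypyrylium ion 8, whose C-b lies 1,5 to the isopropyl methine through O–C4=C3 of quinolone A, so a suprafacial 1,5-hydride shift over a six-membered transition state should give C-b–H and ion 9, an aryl oxocarbenium at C-q beside a silyl dienol ether that is nucleophilic at C-a. The closest known reaction type is the Lewis-acid-catalysed 1,5-hydride shift/cyclization (internal redox) of ortho-alkoxyaryl alkylidene malonates and enones to chromans, together with silyl triflate activation of chromones toward attack at C2; new here are the γ-pyranone as hydride acceptor and an isopropyl ether of a vinylogous acid as donor. Ring A then closes by a Mukaiyama-aldol (Prins-type) attack of C-a on C-q, 6-endo-trig at the oxocarbenium and exo to the enol ether, which forms the quaternary O–CMe2 carbon and passes the silyl group to the next molecule of 7. C-b is created by hydride delivery to either face (hence the racemate) and C-a is fixed relative to it, because the three-atom O–C4=C3 tether hanging from C-b can reach only the same face of C-a, so the ring fusion must be cis. The step needs hydride transfer to beat loss of the isopropyl group and C–C collapse to beat proton loss from 9; the 1,5-geometry, the doubly methyl-stabilized oxocarbenium and the intimate ion pair should secure both. The isomerization is downhill (an enone π bond is traded for a C–H and a C–C σ bond) and uses no external oxidant or reductant.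

**Step 6**
Reactants: 10 rac-(aR,bS) ketone from step 5
Product: 11 (aR,bS,cS)-carbinol (C-c = CH–OH; OH on the face of C-q)
Conditions: RuCl[(S,S)-TsDPEN](p-cymene) (2 mol %), HCO2H/Et3N (5:2), CH2Cl2, 0 °C, to about half conversion
Reagents that add atoms: none
Why: Noyori-type asymmetric transfer hydrogenation run as a kinetic resolution: for the (aR,bS)-ketone the carbonyl face preferred by the (S,S)-catalyst (by analogy with 4-chromanone) is also the open convex face of the two ring-fusion hydrogens, so this enantiomer should be reduced fast to the (cS)-carbinol while the mismatched mirror-image ketone stays behind and is separated.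

**Step 7**
Reactants: 11 (aR,bS,cS)-carbinol from step 6
Product: 12 (aR,bS,cR)-methallyl compound (C-c carries CH2C(CH3)=CH2)
Conditions: trimethyl(2-methylallyl)silane, InCl3 (10 mol %), CH2Cl2, −20 to 0 °C
Reagents that add atoms: trimethyl(2-methylallyl)silane (C=C(C)C[Si](C)(C)C)
Why: Lewis-acid-mediated SN1 substitution by the allylsilane (Hosomi–Sakurai type): ionization at C-c is assisted by the ring-B oxygen through C4=C3 of quinolone B, and the nucleophile should add to the planar C-c from the convex face of the cis-fused bicycle, anti to C-q on C-a, which places the side chain trans to C-q and sets C-c as R whatever the carbinol configuration was.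

**Step 8**
Reactants: 12 (aR,bS,cR)-methallyl compound from step 7
Product: 13 CNP0202276.1, (aR,bS,cR)
Conditions: Co(acac)2 (20 mol %), PhSiH3, O2 (1 atm), i-PrOH/THF, 23 °C
Reagents that add atoms: dioxygen (O=O)
Why: Mukaiyama hydration (metal-hydride hydrogen-atom transfer): hydrogen adds to the terminal CH2 of the only unhindered, electron-rich alkene, and the tertiary radical is trapped by O2 and reduced to the tertiary alcohol without touching any stereocenter.

**Compound list**

1 | 4-hydroxy-1-methylquinolin-2(1H)-one | Cn1c(=O)cc(O)c2ccccc12 | starting material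
2 | 4-hydroxy-1-methyl-2-oxo-1,2-dihydroquinoline-3-carbaldehyde | Cn1c(=O)c(C=O)c(O)c2ccccc12 | intermediate
3 | 3-acetyl-4-hydroxy-1-methylquinolin-2(1H)-one | CC(=O)c1c(O)c2ccccc2n(C)c1=O | starting material
4 | (E)-4-hydroxy-3-[3-(4-hydroxy-1-methyl-2-oxo-1,2-dihydroquinolin-3-yl)prop-2-enoyl]-1-methylquinolin-2(1H)-one | Cn1c(=O)c(C(=O)/C=C/c3c(O)c4ccccc4n(C)c3=O)c(O)c2ccccc12 | intermediate
5 | racemic 2-(4-hydroxy-1-methyl-2-oxo-1,2-dihydroquinolin-3-yl)-6-methyl-2,3-dihydro-4H-pyrano[3,2-c]quinoline-4,5(6H)-dione | Cn1c(=O)c(C3CC(=O)c4c(O3)c5ccccc5n(C)c4=O)c(O)c2ccccc12 | intermediate (not isolated)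
6 | 2-(4-hydroxy-1-methyl-2-oxo-1,2-dihydroquinolin-3-yl)-6-methyl-4H-pyrano[3,2-c]quinoline-4,5(6H)-dione | Cn1c(=O)c(C3=CC(=O)c4c(O3)c5ccccc5n(C)c4=O)c(O)c2ccccc12 | intermediate
7 | 6-methyl-2-[1-methyl-2-oxo-4-(propan-2-yloxy)-1,2-dihydroquinolin-3-yl]-4H-pyrano[3,2-c]quinoline-4,5(6H)-dione | CC(C)Oc1c(C3=CC(=O)c4c(O3)c5ccccc5n(C)c4=O)c(=O)n(C)c2ccccc12 | intermediate
8 | 4-(trimethylsilyloxy)pyrylium triflate of 7 (silylated at the C-c oxygen) | CC(C)OC1=C(C3=CC(O[Si](C)(C)C)=C4C(=[O+]3)c5ccccc5N(C)C4=O)C(=O)N(C)c2ccccc12.[O-]S(=O)(=O)C(F)(F)F | intermediate (not isolated)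
9 | racemic 2H-pyran silyl dienol ether (C-b–H) whose quinolone A oxygen carries the propan-2-ylidene oxocarbenium ion; triflate | CC(C)=[O+]C1=C(C3C=C(O[Si](C)(C)C)c4c(O3)c5ccccc5n(C)c4=O)C(=O)N(C)c2ccccc12.[O-]S(=O)(=O)C(F)(F)F | intermediate (not isolated)
10 | rac-(aR,bS) cis-fused pentacyclic ketone (target skeleton with C-c as C=O; racemate, the enantiomer carried on is drawn) | Cn1c(=O)c2c(c3ccccc31)OC(C)(C)[C@H]1[C@@H]2Oc2c(c(=O)n(C)c3ccccc23)C1=O | intermediate
11 | (aR,bS,cS)-carbinol (C-c = CH–OH) | Cn1c(=O)c2c(c3ccccc31)OC(C)(C)[C@H]1[C@@H]2Oc2c(c(=O)n(C)c3ccccc23)[C@H]1O | intermediate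
12 | (aR,bS,cR)-methallyl compound (C-c–CH2C(CH3)=CH2) | Cn1c(=O)c2c(c3ccccc31)OC(C)(C)[C@H]1[C@@H]2Oc2c(c(=O)n(C)c3ccccc23)[C@@H]1CC(C)=C | intermediate
13 | CNP0202276.1, (aR,bS,cR) | Cn1c(=O)c2c(c3ccccc31)OC(C)(C)[C@H]1[C@@H]2Oc2c(c(=O)n(C)c3ccccc23)[C@@H]1CC(C)(C)O | target

**Totals and risks**

Total step count: 8. Longest linear sequence: 8 steps (1 to 13).

Steps most likely to fail:

- **Step 5.** The hydride shift may be too slow on this acceptor/donor pair, so that acid-induced loss of the isopropyl group or proton loss from ion 9 takes over. Fallback with external redox reagents, setting out from 6 and returning at 10. Copper-mediated Chan–Lam-type O-alkenylation of 6 (Cu(OAc)2, pyridine, 2-isopropenyl-4,4,5,5-tetramethyl-1,3,2-dioxaborolane, air) would give the isopropenyl ether of 6, F1. Conjugate reduction of its pyranone with LiBH(s-Bu)3 at −78 °C and trapping of the enolate with TBSOTf would give the racemic 4-silyloxy-2H-pyran silyl enol ether, F2. TfOH (1 equiv, CH2Cl2, −78 °C) would protonate the isopropenyl ether, and the silyl enol ether would close ring A by a Mukaiyama-aldol-type addition to the resulting oxocarbenium, cis for the same tether reason, to give 10.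

- **Step 7.** The cation may lose the C-a proton (giving a 2H-pyran and erasing C-a) or be attacked on the wrong face. Fallback by a radical path, setting out from 11 and returning at 12. NaH, CS2 and MeI would convert 11 into the S-methyl xanthate of 11, F3. Keck radical allylation (tributyl(2-methylallyl)stannane, AIBN, benzene, 80 °C) would then deliver the methallyl group to the C-c radical from the convex face without any cation.

- **Step 6.** The resolution may be poorly selective, or the basic medium may open ring B by retro-oxa-Michael reaction and scramble the ring fusion. Fallback by classical resolution, setting out from 10 and returning at 11. Luche reduction (NaBH4, CeCl3·7H2O, MeOH, −40 °C) would give the racemic carbinol, F4. Steglich esterification with (S)-2-methoxy-2-phenylacetic acid (DCC, DMAP) would give the ester of the (aR,bS,cS)-carbinol, F5, and the ester of its mirror-image carbinol, F6, to be separated by chromatography. Saponification of F5 (LiOH, THF/H2O) would give 11.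

**Further compounds**

F1 | step 5 | 6-methyl-2-[1-methyl-2-oxo-4-(prop-1-en-2-yloxy)-1,2-dihydroquinolin-3-yl]-4H-pyrano[3,2-c]quinoline-4,5(6H)-dione | C=C(C)Oc1c(C3=CC(=O)c4c(O3)c5ccccc5n(C)c4=O)c(=O)n(C)c2ccccc12
F2 | step 5 | racemic 4-(tert-butyldimethylsilyloxy)-6-methyl-2-[1-methyl-2-oxo-4-(prop-1-en-2-yloxy)-1,2-dihydroquinolin-3-yl]-2H-pyrano[3,2-c]quinolin-5(6H)-one | C=C(C)Oc1c(C3C=C(O[Si](C)(C)C(C)(C)C)c4c(O3)c5ccccc5n(C)c4=O)c(=O)n(C)c2ccccc12
F3 | step 7 | O-[(aR,bS,cS)-carbinol 11] S-methyl dithiocarbonate | Cn1c(=O)c2c(c3ccccc31)OC(C)(C)[C@H]1[C@@H]2Oc2c(c(=O)n(C)c3ccccc23)[C@H]1OC(=S)SC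
F4 | step 6 | racemic carbinol (racemate of 11; the (aR,bS,cS) enantiomer is drawn) | Cn1c(=O)c2c(c3ccccc31)OC(C)(C)[C@H]1[C@@H]2Oc2c(c(=O)n(C)c3ccccc23)[C@H]1O
F5 | step 6 | (S)-2-methoxy-2-phenylacetate of the (aR,bS,cS)-carbinol | Cn1c(=O)c2c(c3ccccc31)OC(C)(C)[C@H]1[C@@H]2Oc2c(c(=O)n(C)c3ccccc23)[C@H]1OC(=O)[C@@H](OC)c1ccccc1
F6 | step 6 | (S)-2-methoxy-2-phenylacetate of the (aS,bR,cR)-carbinol | Cn1c(=O)c2c(c3ccccc31)OC(C)(C)[C@@H]1[C@H]2Oc2c(c(=O)n(C)c3ccccc23)[C@@H]1OC(=O)[C@@H](OC)c1ccccc1
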